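Chains stop growing here.

all flasks: Q 18 mM

| charge | D | remark | time |
|---|---|---|---|
| alder | 1.5 M | run made earlier |  |
| Wednesday's | 1.0 M |  | 5.0 min |
| Saturday's | 2.0 M |  | 5.0 min |

alder run (percent of the D charged)

| time / min | G / % |
|---|---|
| 0.200 | 40.6 |
| 0.333 | 52.7 |
| 0.500 | 61.4 |
| 0.667 | 64.8 |
| 1.00 | 69.5 |
| 1.50 | 72.6 |
| 2.50 | 71.8 |

(each reading ± 0.5 percentage points)

- the average divides the monomer in chains by the number of chains begun, living and dead together
- what may be going on: D + Q -> L + G; D + L -> G + L; L -> Z
- the earlier runs do not show the number of chains; that part of a forecast is a guess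

1. which of the two ends with the longer chains by the average number of monomer units in a chain (chains begun, living or dead) ("neither" if they lie within 10 %) (Wednesday's / Saturday's / neither)
2. average number of monomer units in a chain (chains begun, living or dead) at the end, Wednesday's
3. average number of monomer units in a chain (chains begun, living or dead) at the end, Saturday's

I took the proposed steps as they stood: L adds D at a rate first order in D and dies to Z without D, so in my reckoning ln(charged D / remaining D) climbs to a ceiling proportional to the L started, with the D charged absent from it, which is the usual dead-end polymerisation. The alder readings stopped rising by 1.50 min, and their last two averaged 72.2 %, so I read the ceiling as 1.28. With 40.6 % already in chains at 0.200 min I saw no lag, so I took L to start equal to the Q charged and defined the reach per unit of Q, the ceiling divided by the Q charge, as g = 71.1 M⁻¹.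

Conversion is then one minus exp(−g·Q), and length is conversion times D charged over Q charged, counting each Q as one chain, which is a guess. Wednesday's and Saturday's hold alder's Q and run 5.0 min, longer than the 1.50 min needed there, so I reckoned 40.1 for Wednesday's and 80.2 for Saturday's.

The forecast said Saturday's, with 40 (37 to 48) for Wednesday's and 81 (74 to 98) for Saturday's, on “first-order death of L, not D-dependent initiation”; it read the stop near 72.5 %, where I read 72.2 %.

The flasks gave 40.7 for Wednesday's and 81.0 for Saturday's, so Saturday's ended with the longer chains, and Wednesday's kept 27 % of its D and Saturday's 27 %.

    D + Q → L + G (k = 1.20 M⁻¹ s⁻¹)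
    D + L → G + L, rate k2*[L]*[D] (k = 3.10 M⁻¹ s⁻¹)
    L → Z (k = 0.0430 s⁻¹)

I then used g on a neighbour of Wednesday's charged with 0.045 M of Q, its D and time held. I reckoned a ceiling of 3.20 for it, hence 4.08 % of D left and a length of 21.3. That flask gave a length of 21.4, against 40.7 in Wednesday's, with 3.7 % of its D left.

The readings come from a simulation for substances that don't exist; noise was put on by code.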